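## Structural features

The target is a germacrane-type sesquiterpene lactone. Its ten-membered carbocycle (C1–C10) is bridged by an oxygen between C3 and C10, so that the C1 ketone, the C2=C3 double bond and the quaternary C10 form a 3(2H)-furanone, and the chain C4–C9 closes a nine-membered ring through that oxygen. A (4Z)-trisubstituted olefin carrying the C15 methyl extends the furanone into a dienone that runs from C1 to C5. An α-methylene-γ-butyrolactone (C11, C12, C13) is fused trans across C7–C8 with its ring oxygen on C8, and the neighbouring C6 carries the tiglate. C6, C7 and C8 are contiguous stereocentres (6S,7R,8S), whereas the quaternary C10 (S) is separated from C8 by the C9 methylene, so the two regions must be related by reagent control or the chiral pool. The methylene lactone and the dienone are Michael acceptors, the lactone can migrate from O8 to O6 under base, and the Z olefin can isomerise by reversible conjugate addition before the ring locks it. The real difficulty is the strained bicycle with five contiguous sp2 carbons next to three contiguous stereocentres, together with the late appearance of the methylene lactone. The key step uses the fact that the C6–O and C7–C11 bonds are anti: this is the pattern left when a trans C6–C7 epoxide is opened at C7 by a carbon nucleophile hung on the C8 oxygen, an event that also closes the lactone ring and frees the C6 hydroxyl.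

## Logic of the disconnections

25 is cut at the acyl–oxygen bond on C6 to give 23 and 24. The tiglate is the most base-labile group and is put on last. This removes an ester and an extra Michael acceptor from all earlier steps. The forward step must acylate a hindered secondary alcohol without adding to C13 and without moving the lactone to O6.

23 is cut at C11=C13 and at C7–C11, which leads through 22 to 21. One operation then accounts for the lactone ring, two skeletal bonds and the C7 stereocentre, and the C6 hydroxyl appears unprotected. The forward step demands that the C11 carbanion reach the rear of the C7–O bond through a five-membered transition state and leave C6, C4 and the dienone alone.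

21 is cut at the O8–C12 ester bond to 19 and 20. This postpones the acidic phosphonoacetate until all strongly basic steps are over. The demand is a mild esterification that neither opens nor shifts the epoxide.

19 is traced through 18 to 16 by cutting the O–C3 bond of the furanone, with 17 as the transient alcohol. The oxygen bridge and the strain of the bicycle are then introduced by a five-membered closure inside a preformed ring and not by a macrocyclisation. The forward step needs the C10 oxygen to be unmasked while the C8 oxygen stays protected.

16 is cut at C1–C2 to the open chain 15. This is the only ring-forming C–C bond that creates no stereocentre, and the Z-enyne turn brings C1 and C6 to the same side. The forward step demands a high-dilution acylation of an acetylide by a hindered acyl donor in the presence of the vinyl epoxide.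

15 is simplified through 14 to 13 by removing the silyl group and the epoxide oxygen. The epoxidation is thereby placed on an open-chain secondary allylic alcohol, where reagent control is reliable. The demand is the matched combination of the C8 configuration and the tartrate.

13 is traced through 12 and 11 to 7 and 10 by cutting C7–C8. The union of an alkenyl iodide and an aldehyde is chemoselective, and the C8 centre it leaves uncontrolled is reset by oxidation and catalyst-controlled reduction. The demand is a reduction whose sense is set by the catalyst and not by the remote C10.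

10 is cut at C6=C7 and goes back through 9 to 8. The Z olefin comes from a commercial alcohol, so only the E iodoalkene has to be made. The demand is that the Z-enal survives oxidation and olefination without isomerising.

7 is traced through 6, 5 and 4 (3 transient) and 2 to 1 by functional-group changes only. C10 comes from the chiral pool and the two carboxyl groups of 1 become C1 and C8. The demand is that the two ends be differentiated, which the dioxolanone and the lactone provide.

## Other disconnections considered

Alternative 1: The furanone is traced back to an isoxazole, which is cut at C1–C2 and at its O–C3 bond into the C8–C10 aldoxime A1 and the silyl-protected Z-enyne A2. In the forward direction A1 would be chlorinated with N-chlorosuccinimide and dehydrochlorinated with triethylamine to the nitrile oxide, which would add to the terminal alkyne of A2 to give the 3,5-disubstituted isoxazole A3. Reductive N–O cleavage and hydrolysis would later release the 1,3-dicarbonyl that closes onto the C10 hydroxyl.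
- In favour: the cycloaddition is regioselective for terminal alkynes and needs no strong base or organometallic reagent, and the aromatic isoxazole protects the dicarbonyl through many steps.
- Against, here: it assembles only the C1–C3 unit, which the chosen plan makes in one acylation (step 13). It adds oxime formation, N–O cleavage, hydrolysis and cyclodehydration, and the reductive unmasking (Mo(CO)6 or H2/Ni) is unlikely to spare a vinyl epoxide. The ten-membered ring, the C6–C8 triad and the lactone remain unsolved.
- Comparison: it is the equal of the chosen plan in taking C10 from the chiral pool, and the better in functional-group tolerance at the fragment union and in the stability of the masked furanone. It is worse in step economy (about four more operations for the same bonds). It also moves the ring closure to C7–C8 or C6–C7, where ring formation creates stereocentres.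

Alternative 2: The diene C2=C3–C4=C5 is cut at C2–C3 and C4–C5. This leads back to the cyclooct-2-enone A4, which carries the lactone, the C6 silyl ether and a 1-propynyl ether on the C10 oxygen. Irradiation near 350 nm would join the enone and the ynol ether (C2–C3 first, five-membered ring), and gentle heating would open the cyclobutene across C2–C5 to the bridged dienone A5, which lacks only C13 and the tiglate.
- In favour: two C–C bonds, the furanone and the ten-membered ring would arise in one flask without high dilution. The conrotatory opening has to turn C1 outward because C1 is tied to C3 through the furanone, so C6 turns inward and the 4Z olefin follows. The triad would be built on an eight-membered ring, where relative control is easier.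
- Against: a 1-propynyl ether of a tertiary alcohol next to a ketone and a lactone is hard to prepare and, having β-hydrogens, can lose a ketene on warming. cis-Cyclooctenones photoisomerise to the strained trans enone in competition with cycloaddition. The later methylenation at C11 must be done by enolate chemistry on the dienone, and A4 with four stereocentres is itself a long synthesis.
- Comparison: it is the better in bonds and rings formed per step and the equal or better in control of the olefin geometry. It is worse in access to its substrate and probably in total step count. Its key step sets no stereocentre, whereas the chosen one sets C7 and delivers the methylene in the same flask.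

Alternative 3: The C6–C7 bond is cut, which leads back to the thirteen-membered diallyl ether A6 in which C6 is joined through oxygen to C13. LiN(SiMe3)2 would remove a C6 proton and the carbanion would undergo a [2,3]-Wittig shift to the ten-membered alcohol A7. This forms C6–C7, breaks O–C13 and unveils the C11=C13 methylene.
- In favour: one concerted step forms a C–C bond, the C6 carbinol, the C7 stereocentre and the exocyclic methylene. The larger ether ring is easier to close than a ten-membered carbocycle, and ring-contracting [2,3]-Wittig shifts are a known reaction type, which the chosen key step is not.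
- Against: the C6 protons are vinylogously acidic through the dienone, so the carbanion is a delocalised trienolate that may react elsewhere, and deprotonation at C13 would give the regioisomeric shift. The needed C6/C7 relationship corresponds to the olefin with C8 cis to the O–CH2 arm, but it passes through a transannular transition state that need not follow the open-chain rule. Afterwards C12 must still be oxidised and lactonised onto O8 and not onto the free O6.
- Comparison: it is the better in precedent and in the number of stereocentres created in the key step (two against one), and the equal in delivering a free C6 hydroxyl beside the methylene unit. It is worse in the oxidation and differentiation steps that follow, which the phosphonoacetate route avoids because C12 arrives at the right oxidation level on the right oxygen.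

Key step: step 17

Remark: carbons are numbered C1–C15 as in the first section; 8 and 24 are taken as commercially available single isomers.

## Steps

Step 1
Reactants: 1 (S)-citramalic acid
Product: 2 2-[(4S)-2,2,4-trimethyl-5-oxo-1,3-dioxolan-4-yl]acetic acid
Conditions: Me2C(OMe)2, TsOH·H2O (cat.), CH2Cl2, 23 °C
Reagents that add atoms: 2,2-dimethoxypropane, COC(C)(C)OC
Why: Acid-catalysed acetal exchange closes the five-membered dioxolanone on the α-hydroxy acid unit in preference to a six-membered ring through the distal carboxyl, which differentiates the two acids; the C10 stereocentre from the chiral pool is not involved.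

Step 2
Reactants: 2 2-[(4S)-2,2,4-trimethyl-5-oxo-1,3-dioxolan-4-yl]acetic acid
Product: 4 (3S)-3-hydroxy-3-methyloxolan-2-one, via hydroxyethyl dioxolanone 3 (not isolated)
Conditions: BH3·SMe2, THF, 0 → 23 °C; MeOH; then TsOH·H2O (cat.), CH2Cl2, 23 °C
Reagents that add atoms: none
Why: Borane reduces the free carboxylic acid much faster than the dioxolanone carbonyl, and acid then lets the new primary alcohol displace acetone from the activated acyl group (lactonisation); C10 is retained.

Step 3
Reactants: 4 (3S)-3-hydroxy-3-methyloxolan-2-one
Product: 5 (2S)-2,4-dihydroxy-N-methoxy-N,2-dimethylbutanamide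
Conditions: MeNHOMe·HCl, AlMe3, CH2Cl2, 0 → 23 °C
Reagents that add atoms: N,O-dimethylhydroxylamine hydrochloride, CNOC.Cl
Why: Weinreb aminolysis of a lactone by the dimethylaluminium amide made from AlMe3 and the amine salt; it frees the C8 hydroxyl and turns C1 into an acyl donor that stops at the ketone stage.

Step 4
Reactants: 5 (2S)-2,4-dihydroxy-N-methoxy-N,2-dimethylbutanamide
Product: 6 (2S)-N-methoxy-N,2-dimethyl-2,4-bis(trimethylsilyloxy)butanamide
Conditions: Me3SiCl, imidazole, DMF, 0 → 23 °C
Reagents that add atoms: chlorotrimethylsilane, C[Si](C)(C)Cl
Why: Silylation of both hydroxyls; the tertiary trimethylsilyl ether withstands bases and organometallics but can later be removed by methanolysis, and capping the primary hydroxyl prevents relactonisation.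

Step 5
Reactants: 6 (2S)-N-methoxy-N,2-dimethyl-2,4-bis(trimethylsilyloxy)butanamide
Product: 7 (2S)-N-methoxy-N,2-dimethyl-4-oxo-2-(trimethylsilyloxy)butanamide (C8 aldehyde)
Conditions: (COCl)2, DMSO, CH2Cl2, −78 → −30 °C; Et3N, −78 → 0 °C
Reagents that add atoms: none
Why: Under Swern conditions a primary trimethylsilyl ether is cleaved by the chlorosulfonium salt and oxidised in the same flask, whereas the hindered tertiary silyl ether is inert, so the C8 aldehyde should form without a separate deprotection; the quaternary C10 cannot epimerise.

Step 6
Reactants: 8 (Z)-3-methylpent-2-en-4-yn-1-ol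
Product: 9 (Z)-3-methylpent-2-en-4-ynal
Conditions: MnO2 (excess), CH2Cl2, 0 → 23 °C, dark
Reagents that add atoms: none
Why: Heterogeneous MnO2 oxidation of an allylic alcohol is neutral and should keep the Z geometry; the volatile aldehyde is carried on as a solution.

Step 7
Reactants: 9 (Z)-3-methylpent-2-en-4-ynal
Product: 10 (1E,3Z)-1-iodo-4-methylhexa-1,3-dien-5-yne
Conditions: CrCl2, CHI3, THF, 0 °C, dark
Reagents that add atoms: iodoform, IC(I)I
Why: Takai olefination: the geminal dichromium species from CHI3 adds to the aldehyde and anti elimination gives the E iodoalkene (the future C6=C7); the terminal alkyne and the Z olefin are tolerated.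

Step 8
Reactants: 7 (2S)-N-methoxy-N,2-dimethyl-4-oxo-2-(trimethylsilyloxy)butanamide; 10 (1E,3Z)-1-iodo-4-methylhexa-1,3-dien-5-yne
Product: 11 (2S,5E,7Z)-4-hydroxy-N-methoxy-N,2,8-trimethyl-2-(trimethylsilyloxy)deca-5,7-dien-9-ynamide (both epimers at the carbinol, C8 of the target)
Conditions: CrCl2, NiCl2 (1 mol%), DMSO, 23 °C
Reagents that add atoms: none
Why: Nozaki–Hiyama–Kishi coupling forms C7–C8 with retention of the E geometry and adds only to the aldehyde, leaving the Weinreb amide, the alkyne and the silyl ether; C8 forms without control and is corrected in steps 9 and 10.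

Step 9
Reactants: 11 dienynol (C8 epimers)
Product: 12 (2S,5E,7Z)-N-methoxy-N,2,8-trimethyl-4-oxo-2-(trimethylsilyloxy)deca-5,7-dien-9-ynamide
Conditions: MnO2, CH2Cl2, 23 °C
Reagents that add atoms: none
Why: MnO2 oxidises the allylic secondary alcohol to the conjugated dienone and so erases the uncontrolled C8 centre.

Step 10
Reactants: 12 dienone
Product: 13 (2S,4S,5E,7Z)-4-hydroxy-N-methoxy-N,2,8-trimethyl-2-(trimethylsilyloxy)deca-5,7-dien-9-ynamide (8S,10S in target numbering)
Conditions: (R)-2-methyl-CBS-oxazaborolidine (20 mol%), catecholborane, toluene, −78 °C
Reagents that add atoms: none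
Why: Corey–Bakshi–Shibata reduction: the dienyl group acts as the large and the CH2 group as the small substituent, so the (R)-oxazaborolidine should deliver hydride to give 8S; catecholborane at −78 °C spares the alkyne and the amide.

Step 11
Reactants: 13 (8S)-dienynol
Product: 14 (2S,4S)-4-hydroxy-N-methoxy-N,2-dimethyl-4-{(2S,3S)-3-[(Z)-2-methylbut-1-en-3-yn-1-yl]oxiran-2-yl}-2-(trimethylsilyloxy)butanamide (6S,7S,8S,10S in target numbering)
Conditions: Ti(OiPr)4 (20 mol%), L-(+)-diisopropyl tartrate (25 mol%), t-BuOOH, 4 Å MS, CH2Cl2, −20 °C
Reagents that add atoms: tert-butyl hydroperoxide, CC(C)(C)OO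
Why: Sharpless epoxidation of a secondary E-allylic alcohol in the matched sense: with L-(+)-tartrate the 8S alcohol is the fast-reacting antipode and oxygen is delivered to the face that gives the erythro (6S,7S) epoxide; only the allylic C6=C7 olefin reacts.

Step 12
Reactants: 14 open-chain epoxy alcohol
Product: 15 C8 tert-butyldimethylsilyl ether of 14
Conditions: t-BuMe2SiCl, imidazole, DMAP (cat.), DMF, 23 °C
Reagents that add atoms: tert-butyldimethylsilyl chloride, CC(C)(C)[Si](C)(C)Cl
Why: Silylation of the secondary alcohol under non-acidic conditions; it blocks lactonisation onto the amide and epoxide migration in the basic steps that follow.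

Step 13
Reactants: 15 C8 silyl ether with C1 Weinreb amide and terminal alkyne
Product: 16 (4Z,6S,7R,8S,10S)-8-(tert-butyldimethylsilyloxy)-6,7-epoxy-4,10-dimethyl-10-(trimethylsilyloxy)cyclodec-4-en-2-yn-1-one
Conditions: LiN(SiMe3)2 (1.3 equiv), THF, 2 mM, slow addition of 15, −78 → 0 °C
Reagents that add atoms: none
Why: The lithium acetylide adds to the Weinreb amide, which has no α-hydrogen, and the chelated tetrahedral adduct survives until work-up, so the ten-membered ynone should form by C1–C2 bond formation; the Z-enyne places C1 and C6 on the same side, the ring contains no trans olefin, and high dilution disfavours dimers.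

Step 14
Reactants: 16 ten-membered ynone
Product: 18 (4Z,6S,7R,8S,10S)-8-(tert-butyldimethylsilyloxy)-3,10:6,7-diepoxy-4,10-dimethylcyclodeca-2,4-dien-1-one, via C10 hydroxy ynone 17 (not isolated)
Conditions: K2CO3 (0.3 equiv), MeOH, 0 → 23 °C
Reagents that add atoms: none
Why: Methanolysis removes only the trimethylsilyl group, and the freed tertiary alcohol adds to C3 of the ynone in a 5-endo-dig oxa-Michael closure, the standard route from α'-hydroxy ynones to 3(2H)-furanones; no stereocentre is touched.

Step 15
Reactants: 18 bridged furanone silyl ether
Product: 19 (4Z,6S,7S,8S,10S)-3,10:6,7-diepoxy-8-hydroxy-4,10-dimethylcyclodeca-2,4-dien-1-one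
Conditions: Bu4NF, AcOH (1:1), THF, 0 → 23 °C
Reagents that add atoms: none
Why: Buffered fluoride cleaves the secondary silyl ether without producing a free alkoxide, so epoxide migration and attack on the dienone are avoided.

Step 16
Reactants: 19 bridged furanone epoxy alcohol; 20 diethylphosphonoacetic acid
Product: 21 bridged furanone with trans (6S,7S) epoxide and (8S) diethylphosphonoacetate ester (key-step precursor)
Conditions: DCC, DMAP (cat.), CH2Cl2, 0 → 23 °C
Reagents that add atoms: none
Why: Steglich esterification of the secondary alcohol with the carbodiimide-activated acid; the conditions are too weakly basic to deprotonate the phosphonoacetate or to open the epoxide.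

Step 17
Reactants: 21 epoxy phosphonoacetate
Product: 23 6-O-detigloyl target (free C6 hydroxyl and trans-fused 8,12-methylene lactone), via α-phosphono lactone 22 (not isolated)
Conditions: LiN(SiMe3)2 (1.1 equiv), THF, 2 mM, −78 → 40 °C; then (CH2O)n, 0 → 23 °C
Reagents that add atoms: formaldehyde (from paraformaldehyde), C=O
Why: Proposed new method: LiN(SiMe3)2 removes a proton from the doubly activated CH2 of the phosphonoacetate, and the lithium-chelated carbanion (C11) attacks C7 on the side opposite to the epoxide C7–O bond while the lithium ion polarises that bond, so the lactone closes as a 5-exo-tet ring (C11, C12, O, C8, C7) and C6 keeps its oxygen as an alkoxide. The alkoxide is then protonated by the much more acidic α-phosphono lactone 22, and the phosphonate carbanion so formed olefinates formaldehyde in a Horner–Wadsworth–Emmons reaction that supplies C13 and expels lithium diethyl phosphate. The closest known reaction type is the intermolecular opening of epoxides by metalated phosphonoacetates to α-phosphono-γ-lactones followed by methylenation with formaldehyde; the ester-tethered version on a vinyl epoxide is without precedent. C7 is the only new stereocentre and is set by inversion at the epoxide carbon, and because O8 and the epoxide oxygen are anti (erythro) in 21 the lactone must come out trans-fused, while C6 and C8 keep their configurations. The step needs attack at C7 and not at the allylic C6, at C4 or at the dienone; the two-atom tether secures this, because only C7 can be reached through a five-membered transition state along the anti trajectory. One equivalent of base is consumed by the departing phosphate, so the product does not stand in excess base, which limits lactone migration to O6 and conjugate addition to the new methylene group.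

Step 18
Reactants: 23 6-O-detigloyl target; 24 (E)-2-methylbut-2-enoyl chloride (tigloyl chloride)
Product: 25 (4Z,6S,7R,8S,10S)-3,10-epoxy-1-oxo-6-[(E)-2-methylbut-2-enoyloxy]germacra-2,4,11(13)-trien-12,8-olide (target)
Conditions: pyridine, DMAP (10 mol%), CH2Cl2, 0 → 23 °C
Reagents that add atoms: none
Why: Acylation of the C6 alcohol by the acid chloride under nucleophilic catalysis; pyridine is too weak a base to move the lactone to O6 or to isomerise the tiglate, and no stereocentre is involved.

## Compound list

1 | (S)-citramalic acid | C[C@](O)(CC(=O)O)C(=O)O | starting material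
2 | 2-[(4S)-2,2,4-trimethyl-5-oxo-1,3-dioxolan-4-yl]acetic acid | C[C@@]1(CC(=O)O)OC(C)(C)OC1=O | intermediate
3 | (5S)-5-(2-hydroxyethyl)-2,2,5-trimethyl-1,3-dioxolan-4-one | C[C@@]1(CCO)OC(C)(C)OC1=O | intermediate (not isolated)
4 | (3S)-3-hydroxy-3-methyloxolan-2-one | C[C@]1(O)CCOC1=O | intermediate
5 | (2S)-2,4-dihydroxy-N-methoxy-N,2-dimethylbutanamide | CON(C)C(=O)[C@@](C)(O)CCO | intermediate
6 | (2S)-N-methoxy-N,2-dimethyl-2,4-bis(trimethylsilyloxy)butanamide | CON(C)C(=O)[C@@](C)(O[Si](C)(C)C)CCO[Si](C)(C)C | intermediate
7 | (2S)-N-methoxy-N,2-dimethyl-4-oxo-2-(trimethylsilyloxy)butanamide | CON(C)C(=O)[C@@](C)(O[Si](C)(C)C)CC=O | intermediate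
8 | (Z)-3-methylpent-2-en-4-yn-1-ol | C#C/C(C)=C\CO | starting material
9 | (Z)-3-methylpent-2-en-4-ynal | C#C/C(C)=C\C=O | intermediate
10 | (1E,3Z)-1-iodo-4-methylhexa-1,3-dien-5-yne | C#C/C(C)=C\C=C\I | intermediate
11 | (2S,5E,7Z)-4-hydroxy-N-methoxy-N,2,8-trimethyl-2-(trimethylsilyloxy)deca-5,7-dien-9-ynamide, both C4 epimers | CON(C)C(=O)[C@@](C)(O[Si](C)(C)C)CC(O)/C=C/C=C(C)\C#C | intermediate
12 | (2S,5E,7Z)-N-methoxy-N,2,8-trimethyl-4-oxo-2-(trimethylsilyloxy)deca-5,7-dien-9-ynamide | CON(C)C(=O)[C@@](C)(O[Si](C)(C)C)CC(=O)/C=C/C=C(C)\C#C | intermediate
13 | (2S,4S,5E,7Z)-4-hydroxy-N-methoxy-N,2,8-trimethyl-2-(trimethylsilyloxy)deca-5,7-dien-9-ynamide | CON(C)C(=O)[C@@](C)(O[Si](C)(C)C)C[C@H](O)/C=C/C=C(C)\C#C | intermediate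
14 | (2S,4S)-4-hydroxy-N-methoxy-N,2-dimethyl-4-{(2S,3S)-3-[(Z)-2-methylbut-1-en-3-yn-1-yl]oxiran-2-yl}-2-(trimethylsilyloxy)butanamide | CON(C)C(=O)[C@@](C)(O[Si](C)(C)C)C[C@H](O)[C@@H]1O[C@H]1/C=C(C)\C#C | intermediate
15 | tert-butyldimethylsilyl ether of 14 at the secondary (C8) hydroxyl | CON(C)C(=O)[C@@](C)(O[Si](C)(C)C)C[C@H](O[Si](C)(C)C(C)(C)C)[C@@H]1O[C@H]1/C=C(C)\C#C | intermediate
16 | (4Z,6S,7R,8S,10S)-8-(tert-butyldimethylsilyloxy)-6,7-epoxy-4,10-dimethyl-10-(trimethylsilyloxy)cyclodec-4-en-2-yn-1-one | O=C1C#C/C(C)=C\[C@@H]2O[C@H]2[C@@H](O[Si](C)(C)C(C)(C)C)C[C@]1(C)O[Si](C)(C)C | intermediate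
17 | (4Z,6S,7R,8S,10S)-8-(tert-butyldimethylsilyloxy)-6,7-epoxy-10-hydroxy-4,10-dimethylcyclodec-4-en-2-yn-1-one | O=C1C#C/C(C)=C\[C@@H]2O[C@H]2[C@@H](O[Si](C)(C)C(C)(C)C)C[C@]1(C)O | intermediate (not isolated)
18 | (4Z,6S,7R,8S,10S)-8-(tert-butyldimethylsilyloxy)-3,10:6,7-diepoxy-4,10-dimethylcyclodeca-2,4-dien-1-one | CC(C)(C)[Si](C)(C)O[C@H]1C[C@]2(C)OC(=CC2=O)/C(C)=C\[C@@H]3O[C@H]31 | intermediate
19 | (4Z,6S,7S,8S,10S)-3,10:6,7-diepoxy-8-hydroxy-4,10-dimethylcyclodeca-2,4-dien-1-one | O[C@H]1C[C@]2(C)OC(=CC2=O)/C(C)=C\[C@@H]3O[C@H]31 | intermediate
20 | diethylphosphonoacetic acid | CCOP(=O)(OCC)CC(=O)O | starting material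
21 | 8-O-(diethylphosphonoacetyl) ester of 19 (6S,7S,8S,10S; key-step precursor) | CCOP(=O)(OCC)CC(=O)O[C@H]1C[C@]2(C)OC(=CC2=O)/C(C)=C\[C@@H]3O[C@H]31 | intermediate
22 | 11-(diethoxyphosphoryl) trans-fused 8,12-lactone with free 6-hydroxyl (C11 epimers) | CCOP(=O)(OCC)C1C(=O)O[C@H]2C[C@]3(C)OC(=CC3=O)/C(C)=C\[C@H](O)[C@H]12 | intermediate (not isolated)
23 | (4Z,6S,7S,8S,10S)-3,10-epoxy-6-hydroxy-1-oxogermacra-2,4,11(13)-trien-12,8-olide (6-O-detigloyl target) | C=C1C(=O)O[C@H]2C[C@]3(C)OC(=CC3=O)/C(C)=C\[C@H](O)[C@H]12 | intermediate
24 | (E)-2-methylbut-2-enoyl chloride (tigloyl chloride) | C/C=C(\C)C(=O)Cl | starting material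
25 | (4Z,6S,7R,8S,10S)-3,10-epoxy-1-oxo-6-[(E)-2-methylbut-2-enoyloxy]germacra-2,4,11(13)-trien-12,8-olide | C=C1C(=O)O[C@H]2C[C@]3(C)OC(=CC3=O)/C(C)=C\[C@H](OC(=O)/C(C)=C/C)[C@H]12 | target

## Step count and least certain steps

Total step count: 18. Longest linear sequence: 16 steps (steps 1–5, then 8–18); steps 6–7 make the second fragment.

**Step 17 (key step).**
- What may go wrong: the ring may hold the C8–C9 bond anti to the epoxide C7–O bond, so that the rear of C7 points into the ring and the tethered carbanion never reaches the anti trajectory. In that case slower processes take over: base-induced isomerisation of the epoxide, attack of the C6 alkoxide on phosphorus or on C12 after a sluggish closure, or conjugate addition to the dienone.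
- Fallback (known chemistry, without the epoxide): it sets out from 13 and comes back at 25.
  - 13 would be silylated (t-BuMe2SiCl, imidazole) to the C8 silyl ether F1.
  - F1 would be closed with LiN(SiMe3)2 as in step 13 to the ten-membered (6E)-dienyl ynone F2.
  - K2CO3 in MeOH would take F2 through the hydroxy ynone F3 to the bridged furanone silyl ether F4.
  - Bu4NF/AcOH would free the macrocyclic (8S)-dienol F5, which would be esterified with 2-bromoacrylic acid (DCC, DMAP) to the 2-bromoacrylate F6.
  - Pd(PPh3)4 (zerovalent palladium, catalytic) with sodium tiglate (NaO2CC(CH3)=CHCH3) in MeCN at 60 °C would then run a Heck cyclisation with anion capture. Oxidative addition into the C11–Br bond and syn carbopalladation of C6=C7 on the O8 face (with the chain drawn extended; 5-exo, C7–C11) would give a C4–C6 allylpalladium unit, which tiglate should capture at C6 anti to the metal. This gives 25 directly, with the same anti relationship of C7–C11 and C6–O as the epoxide route.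

**Step 13 (ring closure at C1–C2).**
- What may go wrong: slow closure of the ten-membered ring would let intermolecular acylation compete, or give the amide base time to degrade the N-methoxy amide or isomerise the epoxide.
- Fallback (non-basic, chromium-mediated): it sets out from 15 and comes back at 16.
  - i-Bu2AlH at −78 °C would reduce the Weinreb amide to the C1 aldehyde F7.
  - N-iodosuccinimide with AgNO3 (catalytic) would convert the terminal alkyne into the iodoalkyne F8.
  - CrCl2 with NiCl2 (catalytic) in THF at high dilution would close the ring to the propargylic alcohol F9 (both C1 epimers, which is of no consequence).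
  - Dess–Martin periodinane would oxidise F9 to 16.

**Step 14 (oxygen bridge).**
- What may go wrong: the strain of the bicycle may slow the 5-endo closure, so that methoxide adds to the ynone without ring closure or the basic medium begins to open the epoxide.
- Fallback: it sets out from 16 and comes back at 18. The trimethylsilyl group would be removed with K2CO3 in MeOH at −20 °C under short contact and the alcohol 17 isolated. (Ph3P)AuNTf2 (monovalent gold, 5 mol%) in CH2Cl2 would then activate the alkyne toward attack by the neutral hydroxyl, so that no alkoxide is present. No new compound arises (F0).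

**Step 10 (C8 configuration).**
- What may go wrong: poor facial selectivity, because the small CH2 flank carries the bulky quaternary C10, so that both C8 epimers form.
- Fallback: it sets out from 11 and comes back at 14. The epimer mixture 11 from step 8 would be submitted directly to the conditions of step 11 with 0.6 equivalents of t-BuOOH, as a kinetic resolution. The 8S epimer should be epoxidised to 14, and the slow-reacting (8R)-dienol F10 would be recovered, oxidised with MnO2 to 12 and returned to the sequence.

## Further compounds

F1 | step 17 | tert-butyldimethylsilyl ether of 13 at the C8 hydroxyl | CON(C)C(=O)[C@@](C)(O[Si](C)(C)C)C[C@H](O[Si](C)(C)C(C)(C)C)/C=C/C=C(C)\C#C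
F2 | step 17 | (4Z,6E,8S,10S)-8-(tert-butyldimethylsilyloxy)-4,10-dimethyl-10-(trimethylsilyloxy)cyclodeca-4,6-dien-2-yn-1-one | O=C1C#C/C(C)=C\C=C\[C@@H](O[Si](C)(C)C(C)(C)C)C[C@]1(C)O[Si](C)(C)C
F3 | step 17 | (4Z,6E,8S,10S)-8-(tert-butyldimethylsilyloxy)-10-hydroxy-4,10-dimethylcyclodeca-4,6-dien-2-yn-1-one | O=C1C#C/C(C)=C\C=C\[C@@H](O[Si](C)(C)C(C)(C)C)C[C@]1(C)O
F4 | step 17 | (4Z,6E,8S,10S)-8-(tert-butyldimethylsilyloxy)-3,10-epoxy-4,10-dimethylcyclodeca-2,4,6-trien-1-one | CC(C)(C)[Si](C)(C)O[C@@H]1/C=C/C=C(C)\C2=CC(=O)[C@@](C)(O2)C1
F5 | step 17 | (4Z,6E,8S,10S)-3,10-epoxy-8-hydroxy-4,10-dimethylcyclodeca-2,4,6-trien-1-one | O[C@@H]1/C=C/C=C(C)\C2=CC(=O)[C@@](C)(O2)C1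
F6 | step 17 | 2-bromoacrylate ester of F5 at the C8 hydroxyl | C=C(Br)C(=O)O[C@@H]1/C=C/C=C(C)\C2=CC(=O)[C@@](C)(O2)C1
F7 | step 13 | C1 aldehyde corresponding to 15 (Weinreb amide reduced) | O=C[C@@](C)(O[Si](C)(C)C)C[C@H](O[Si](C)(C)C(C)(C)C)[C@@H]1O[C@H]1/C=C(C)\C#C
F8 | step 13 | iodoalkyne of F7 | O=C[C@@](C)(O[Si](C)(C)C)C[C@H](O[Si](C)(C)C(C)(C)C)[C@@H]1O[C@H]1/C=C(C)\C#CI
F9 | step 13 | C1 alcohol corresponding to 16 (both C1 epimers) | OC1C#C/C(C)=C\[C@@H]2O[C@H]2[C@@H](O[Si](C)(C)C(C)(C)C)C[C@]1(C)O[Si](C)(C)C
F0 | step 14 | none | none
F10 | step 10 | (2S,4R,5E,7Z)-4-hydroxy-N-methoxy-N,2,8-trimethyl-2-(trimethylsilyloxy)deca-5,7-dien-9-ynamide | CON(C)C(=O)[C@@](C)(O[Si](C)(C)C)C[C@@H](O)/C=C/C=C(C)\C#C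
A1 | alternative 1 | (2S)-4-(4-methoxybenzyloxy)-2-methyl-2-(triethylsilyloxy)butanal oxime | COc1ccc(COCC[C@](C)(O[Si](CC)(CC)CC)C=NO)cc1
A2 | alternative 1 | tert-butyldimethylsilyl ether of (Z)-3-methylpent-2-en-4-yn-1-ol | C#C/C(C)=C\CO[Si](C)(C)C(C)(C)C
A3 | alternative 1 | 3,5-disubstituted isoxazole joining C8–C10 to C2–C6 | COc1ccc(COCC[C@](C)(O[Si](CC)(CC)CC)c2cc(/C(C)=C\CO[Si](C)(C)C(C)(C)C)on2)cc1
A4 | alternative 2 | cis-cyclooct-2-enone with fused 8,12-lactone, C6 silyl ether and C10 1-propynyl ether | CC#CO[C@@]1(C)C[C@@H]2OC(=O)C[C@H]2[C@@H](O[Si](C)(C)C(C)(C)C)/C=C\C1=O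
A5 | alternative 2 | bridged furanone with C6 silyl ether and lactone lacking C13 | C1C(=O)O[C@H]2C[C@]3(C)OC(=CC3=O)/C(C)=C\[C@H](O[Si](C)(C)C(C)(C)C)[C@H]12
A6 | alternative 3 | thirteen-membered C6–O–C13 diallyl ether with furanone, C8 and C12 silyl ethers | C/C1=C/COC/C(CO[Si](C)(C)C(C)(C)C)=C\[C@@H](O[Si](C)(C)C(C)(C)C)C[C@]2(C)OC1=CC2=O
A7 | alternative 3 | ten-membered furanone C6 alcohol with C11 methylene, C8 and C12 silyl ethers | C=C(CO[Si](C)(C)C(C)(C)C)[C@H]1[C@@H](O)/C=C(C)\C2=CC(=O)[C@@](C)(O2)C[C@@H]1O[Si](C)(C)C(C)(C)C
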